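**Assumption:** the radical peroxidation cannot control the tertiary peroxy carbon, so its two epimers are carried as a 1:1 mixture from step 9 and separated after step 11 (at most 50% of the wanted epimer). Locants C-3, C-4, C-4a, C-7a follow the furo[3,2-c][1,2]dioxin-6-one name of the target.

**Retrosynthetic overview**
1. The 1,2-dioxane ring is formed last, by 6-exo peroxy-Michael addition of a tertiary hydroperoxide onto a γ,γ-disubstituted butenolide; this fixes C-7a cis to C-4a.
2. The hydroperoxide comes from a 1,1-disubstituted alkene by cobalt-catalysed hydroperoxysilylation (C-3, epimers separated at the end).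
3. The butenolide ring is formed first, from a Z-enoate made by Still–Gennari olefination of an α-silyloxy aldehyde; the alkene comes from ketone methylenation.
4. The key C-4/C-4a bond comes from an enantioselective copper–bis(oxazoline) Mukaiyama aldol of the kinetic enol silane of octadecan-2-one with methyl pyruvate, which sets the quaternary carbinol C-4a.

**Route**

Step 1
Reactants: 1 octadecan-2-one
Product: 3 trimethyl(octadec-1-en-2-yloxy)silane, via lithium octadec-1-en-2-olate 2 (not isolated)
Conditions: LiN(iPr)2 (LDA, commercial solution, 1.1 equiv), THF, −78 °C; then Me3SiCl, −78 °C → rt; pentane, filtration, short-path distillation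
Reagents that add atoms: chlorotrimethylsilane, C[Si](C)(C)Cl
Why: Kinetic deprotonation by the bulky amide at −78 °C takes a proton from the methyl side and O-silylation traps the terminal enolate (kinetic enol silane formation); the minor internal isomer is removed after step 2.

Step 2
Reactants: 3 trimethyl(octadec-1-en-2-yloxy)silane; 4 methyl pyruvate (methyl 2-oxopropanoate)
Product: 6 methyl (S)-2-hydroxy-2-methyl-4-oxoicosanoate, via trimethylsilyl ether 5 (not isolated)
Conditions: Cu(OTf)2 (10 mol%), 2,2′-(propane-2,2-diyl)bis[(4S)-4-tert-butyl-4,5-dihydrooxazole] (11 mol%), THF, −78 °C; then 1 N HCl, THF, rt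
Reagents that add atoms: none
Why: Catalytic enantioselective Mukaiyama aldol: pyruvate chelates the square-planar divalent copper centre through both carbonyl oxygens, a tert-butyl group of the (S,S)-ligand blocks the re face, and the enol silane adds to the si face to give the (S)-carbinol (future C-4a).

Step 3
Reactants: 6 methyl (S)-2-hydroxy-2-methyl-4-oxoicosanoate
Product: 7 methyl (S)-2-[(tert-butyldimethylsilyl)oxy]-2-methyl-4-oxoicosanoate
Conditions: TBSOTf (1.3 equiv), 2,6-lutidine, CH2Cl2, −78 → 0 °C
Reagents that add atoms: tert-butyldimethylsilyl trifluoromethanesulfonate, CC(C)(C)[Si](C)(C)OS(=O)(=O)C(F)(F)F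
Why: Silyl triflate silylation of the hindered tertiary alcohol; it blocks retro-aldol cleavage and protects the hydroxyl for the next four steps without touching the stereocentre.

Step 4
Reactants: 7 methyl (S)-2-[(tert-butyldimethylsilyl)oxy]-2-methyl-4-oxoicosanoate
Product: 8 methyl (S)-2-[(tert-butyldimethylsilyl)oxy]-2-methyl-4-methylideneicosanoate
Conditions: Zn, CH2Br2, TiCl4, THF (pre-formed reagent); then 7, CH2Cl2, 0 °C → rt
Reagents that add atoms: dibromomethane, BrCBr
Why: Takai–Lombardo methylenation: the non-basic zinc/titanium methylene reagent converts the enolisable ketone into the 1,1-disubstituted alkene without β-elimination of the silyloxy group and does not react with the ester.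

Step 5
Reactants: 8 methyl (S)-2-[(tert-butyldimethylsilyl)oxy]-2-methyl-4-methylideneicosanoate
Product: 9 (S)-2-[(tert-butyldimethylsilyl)oxy]-2-methyl-4-methylideneicosan-1-ol
Conditions: iBu2AlH (DIBAL-H, 2.5 equiv), CH2Cl2, −78 → 0 °C; aq. potassium sodium tartrate
Reagents that add atoms: none
Why: Hydride reduction of the hindered ester fully to the primary alcohol (more dependable than stopping at the aldehyde); the aluminium alkoxide at low temperature does not cause silyl migration and the isolated alkene is inert.

Step 6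
Reactants: 9 (S)-2-[(tert-butyldimethylsilyl)oxy]-2-methyl-4-methylideneicosan-1-ol
Product: 10 (S)-2-[(tert-butyldimethylsilyl)oxy]-2-methyl-4-methylideneicosanal
Conditions: Dess–Martin periodinane, CH2Cl2, 0 °C → rt
Reagents that add atoms: none
Why: Dess–Martin oxidation stops at the aldehyde, which has no α-hydrogen and so cannot epimerise or enolise.

Step 7
Reactants: 10 (S)-2-[(tert-butyldimethylsilyl)oxy]-2-methyl-4-methylideneicosanal
Product: 11 methyl (2Z,4S)-4-[(tert-butyldimethylsilyl)oxy]-4-methyl-6-methylidenedocos-2-enoate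
Conditions: (CF3CH2O)2P(O)CH2CO2Me, KN(SiMe3)2, 18-crown-6, THF, −78 °C
Reagents that add atoms: methyl bis(2,2,2-trifluoroethyl)phosphonoacetate, COC(=O)CP(=O)(OCC(F)(F)F)OCC(F)(F)F
Why: Still–Gennari variant of the Horner–Wadsworth–Emmons olefination: the trifluoroethyl phosphonate with a dissociated potassium counter-ion eliminates rapidly from the kinetic adduct and gives the Z-enoate.

Step 8
Reactants: 11 methyl (2Z,4S)-4-[(tert-butyldimethylsilyl)oxy]-4-methyl-6-methylidenedocos-2-enoate
Product: 13 (S)-5-methyl-5-(2-methylideneoctadecyl)furan-2(5H)-one, via hydroxy Z-enoate 12 (not isolated)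
Conditions: HF·pyridine, pyridine, THF, 0 °C → rt
Reagents that add atoms: none
Why: Fluoride cleaves the Si–O bond and the freed tertiary hydroxyl, held cis to the ester, lactonises spontaneously to the butenolide (desilylation–lactonisation); any E-enoate cannot cyclise and is removed.

Step 9
Reactants: 13 (S)-5-methyl-5-(2-methylideneoctadecyl)furan-2(5H)-one
Product: 14 (5S)-5-methyl-5-[(2R)-2-methyl-2-(triethylsilylperoxy)octadecyl]furan-2(5H)-one (1:1 mixture with its 2S epimer)
Conditions: Co(thd)2 [cobalt bis(2,2,6,6-tetramethylheptane-3,5-dionate), 10 mol%], O2 (1 atm), Et3SiH (2 equiv), ClCH2CH2Cl, rt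
Reagents that add atoms: dioxygen, O=O; triethylsilane, CC[SiH](CC)CC
Why: Mukaiyama–Isayama hydroperoxysilylation: a cobalt hydride delivers a hydrogen atom to the terminal CH2 of the electron-rich 1,1-disubstituted alkene (Markovnikov) in preference to the electron-poor butenolide alkene, and the planar tertiary radical traps O2 from either face, so the new peroxy centre forms as both epimers.

Step 10
Reactants: 14 (5S)-5-methyl-5-[(2R)-2-methyl-2-(triethylsilylperoxy)octadecyl]furan-2(5H)-one (1:1 mixture with its 2S epimer)
Product: 15 (5S)-5-[(2R)-2-hydroperoxy-2-methyloctadecyl]-5-methylfuran-2(5H)-one (1:1 mixture with its 2S epimer)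
Conditions: HCl (cat.), MeOH, 0 °C
Reagents that add atoms: none
Why: Acid-catalysed methanolysis of the labile O–Si bond of the silyl peroxide frees the tertiary hydroperoxide without touching the O–O bond or the butenolide.

Step 11
Reactants: 15 (5S)-5-[(2R)-2-hydroperoxy-2-methyloctadecyl]-5-methylfuran-2(5H)-one (1:1 mixture with its 2S epimer)
Product: 16 (3R,4aS,7aS)-3-hexadecyl-3,4a-dimethyltetrahydro-3H-furo[3,2-c][1,2]dioxin-6(4H)-one
Conditions: Et2NH (0.5 equiv), CF3CH2OH, rt; silica chromatography, then preparative HPLC if needed, to remove the (3S) epimer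
Reagents that add atoms: none
Why: 6-exo-trig peroxy-Michael addition: the hydroperoxide is tethered to the butenolide γ-carbon and can reach the β-carbon only from its own face, so the ring fusion is cis (7aS); the (3R) epimer, with the 3- and 4a-methyl groups cis (NOESY), is the target and is separated from its diastereomer.

**Compound list**
1 | octadecan-2-one | CCCCCCCCCCCCCCCCC(C)=O | starting material
2 | lithium octadec-1-en-2-olate | [Li+].[O-]C(=C)CCCCCCCCCCCCCCCC | intermediate
3 | trimethyl(octadec-1-en-2-yloxy)silane | C=C(O[Si](C)(C)C)CCCCCCCCCCCCCCCC | intermediate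
4 | methyl pyruvate | CC(=O)C(=O)OC | starting material
5 | methyl (S)-2-methyl-4-oxo-2-(trimethylsilyloxy)icosanoate | CCCCCCCCCCCCCCCCC(=O)C[C@](C)(O[Si](C)(C)C)C(=O)OC | intermediate
6 | methyl (S)-2-hydroxy-2-methyl-4-oxoicosanoate | CCCCCCCCCCCCCCCCC(=O)C[C@](C)(O)C(=O)OC | intermediate
7 | methyl (S)-2-[(tert-butyldimethylsilyl)oxy]-2-methyl-4-oxoicosanoate | CCCCCCCCCCCCCCCCC(=O)C[C@](C)(O[Si](C)(C)C(C)(C)C)C(=O)OC | intermediate
8 | methyl (S)-2-[(tert-butyldimethylsilyl)oxy]-2-methyl-4-methylideneicosanoate | CCCCCCCCCCCCCCCCC(=C)C[C@](C)(O[Si](C)(C)C(C)(C)C)C(=O)OC | intermediate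
9 | (S)-2-[(tert-butyldimethylsilyl)oxy]-2-methyl-4-methylideneicosan-1-ol | CCCCCCCCCCCCCCCCC(=C)C[C@](C)(O[Si](C)(C)C(C)(C)C)CO | intermediate
10 | (S)-2-[(tert-butyldimethylsilyl)oxy]-2-methyl-4-methylideneicosanal | CCCCCCCCCCCCCCCCC(=C)C[C@](C)(O[Si](C)(C)C(C)(C)C)C=O | intermediate
11 | methyl (2Z,4S)-4-[(tert-butyldimethylsilyl)oxy]-4-methyl-6-methylidenedocos-2-enoate | CCCCCCCCCCCCCCCCC(=C)C[C@](C)(O[Si](C)(C)C(C)(C)C)/C=C\C(=O)OC | intermediate
12 | methyl (2Z,4S)-4-hydroxy-4-methyl-6-methylidenedocos-2-enoate | CCCCCCCCCCCCCCCCC(=C)C[C@](C)(O)/C=C\C(=O)OC | intermediate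
13 | (S)-5-methyl-5-(2-methylideneoctadecyl)furan-2(5H)-one | CCCCCCCCCCCCCCCCC(=C)C[C@]1(C)OC(=O)C=C1 | intermediate
14 | (5S)-5-methyl-5-[(2R)-2-methyl-2-(triethylsilylperoxy)octadecyl]furan-2(5H)-one (drawn epimer; formed 1:1 with the 2S epimer) | CCCCCCCCCCCCCCCC[C@@](C)(OO[Si](CC)(CC)CC)C[C@]1(C)OC(=O)C=C1 | intermediate
15 | (5S)-5-[(2R)-2-hydroperoxy-2-methyloctadecyl]-5-methylfuran-2(5H)-one (drawn epimer; 1:1 with the 2S epimer) | CCCCCCCCCCCCCCCC[C@@](C)(OO)C[C@]1(C)OC(=O)C=C1 | intermediate
16 | (3R,4aS,7aS)-3-hexadecyl-3,4a-dimethyltetrahydro-3H-furo[3,2-c][1,2]dioxin-6(4H)-one (cis-fused peroxylactone) | CCCCCCCCCCCCCCCC[C@]1(C)C[C@]2(C)OC(=O)C[C@@H]2OO1 | target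

**Totals**
Total step count: 11. Longest linear sequence: 11 steps (from octadecan-2-one).

**Three steps most likely to fail**

Step 2 (aldol). The risk is enantioselectivity near 90–95% ee with a simple ketone enol silane, plus a few percent of internal enol silane. The minor enantiomer cannot be removed later, so 6 is assayed by chiral HPLC and recrystallised, and its absolute configuration is confirmed before going on. The facial sense stated in step 2 rests on the chelate model and on recall of this catalyst system; if 6 proved to be (R), the (R,R)-ligand would be used.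

The fallback sets out from 4 and comes back at 5. S-Ethyl thioacetate is converted (LiN(iPr)2, Me3SiCl, THF, −78 °C) into [1-(ethylsulfanyl)ethenyl]oxy(trimethyl)silane F1, a nucleophile with no regiochemical ambiguity that belongs to the best substrate class for this catalyst. Its aldol with 4 under the step 2 catalyst, worked up without acid, gives methyl (S)-4-(ethylsulfanyl)-2-methyl-4-oxo-2-(trimethylsilyloxy)butanoate F2. Fukuyama coupling of this thioester with hexadecylzinc iodide F3 (from 1-iodohexadecane and Zn dust) and PdCl2(PPh3)2 in toluene/THF gives ketone 5, which the acid work-up of step 2 turns into 6.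

Step 7 (Z-olefination). The risk is slow reaction or eroded Z-selectivity with the hindered α-quaternary aldehyde.

The fallback sets out from 10 and comes back at 11. Homologation of 10 with dimethyl (1-diazo-2-oxopropyl)phosphonate and K2CO3 in MeOH gives (S)-tert-butyldimethyl[(3-methyl-5-methylidenehenicos-1-yn-3-yl)oxy]silane F4. Treatment with n-BuLi and then ClCO2Me (THF, −78 °C) gives methyl (S)-4-[(tert-butyldimethylsilyl)oxy]-4-methyl-6-methylidenedocos-2-ynoate F5. Semi-hydrogenation (H2, Pd on CaCO3 poisoned with Pb(OAc)2, quinoline, EtOAc) gives 11, its Z geometry fixed by syn addition of hydrogen, while the 1,1-disubstituted alkene is left alone.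

Step 9 (cobalt peroxidation). The risks are competing hydrogen-atom transfer to the butenolide alkene or reduction of the peroxide; the lack of control at the peroxy carbon is inherent.

The fallback sets out from 13 and comes back at 15, replacing the radical process with an ionic one. HBr (33% in AcOH) in CH2Cl2 at 0 °C adds in the Markovnikov sense to the 1,1-disubstituted alkene to give (5S)-5-(2-bromo-2-methyloctadecyl)-5-methylfuran-2(5H)-one F6 (both configurations at the bromide carbon). Silver-assisted perhydrolysis (anhydrous H2O2 in Et2O, silver trifluoroacetate AgOCOCF3, 0 °C) then gives hydroperoxide 15 as the same 1:1 epimer mixture, skipping 14.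

**Further compounds**
F1 | step 2 | [1-(ethylsulfanyl)ethenyl]oxy(trimethyl)silane | C=C(O[Si](C)(C)C)SCC
F2 | step 2 | methyl (S)-4-(ethylsulfanyl)-2-methyl-4-oxo-2-(trimethylsilyloxy)butanoate | CCSC(=O)C[C@](C)(O[Si](C)(C)C)C(=O)OC
F3 | step 2 | hexadecylzinc iodide | CCCCCCCCCCCCCCCC[Zn]I
F4 | step 7 | (S)-tert-butyldimethyl[(3-methyl-5-methylidenehenicos-1-yn-3-yl)oxy]silane | CCCCCCCCCCCCCCCCC(=C)C[C@](C)(O[Si](C)(C)C(C)(C)C)C#C
F5 | step 7 | methyl (S)-4-[(tert-butyldimethylsilyl)oxy]-4-methyl-6-methylidenedocos-2-ynoate | CCCCCCCCCCCCCCCCC(=C)C[C@](C)(O[Si](C)(C)C(C)(C)C)C#CC(=O)OC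
F6 | step 9 | (5S)-5-(2-bromo-2-methyloctadecyl)-5-methylfuran-2(5H)-one (both epimers at the bromide carbon) | CCCCCCCCCCCCCCCCC(C)(Br)C[C@]1(C)OC(=O)C=C1
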